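All runs are calculated with constants of no real substance; the scatter is artificial.

Slowness is what target shows in the three earlier runs: it climbs over minutes, yet at 2.00 min in the north-west run starting material, target and uncatalysed product together account for 45.0% of the charge, so the rest stands in something unlisted.

| setting | north-west | east | south-east | flask |
|---|---|---|---|---|
| starting material | 0.50 M | 0.50 M | 0.25 M | 0.50 M |
| partner | 1.7 equiv | 3.8 equiv | 2.5 equiv | 2.50 equiv |
| free catalyst | 20 mol% | 20 mol% | 20 mol% | 20 mol% |
| remark | run made earlier | run made earlier | run made earlier |  |
| time |  |  |  | 15 min |

| run | time / min | uncatalysed product / % | target / % | starting material / % |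
|---|---|---|---|---|
| north-west | 2.00 | 15.2 | 10.0 | 19.8 |
| north-west | 5.00 | 25.0 | 21.0 | 13.5 |
| north-west | 10.0 | 35.6 | 32.0 | 8.6 |
| north-west | 15.0 | 38.4 | 37.4 | 4.5 |
| east | 4.00 | 39.3 | 26.6 | 7.8 |
| east | 8.00 | 49.5 | 37.9 | 3.7 |
| east | 12.0 | 52.1 | 41.1 | 0.5 |
| east | 15.0 | 53.8 | 41.3 | 0.6 |
| south-east | 4.00 | 19.9 | 8.0 | 18.6 |
| south-east | 8.00 | 30.7 | 16.4 | 13.1 |
| south-east | 12.0 | 39.0 | 17.7 | 10.1 |
| south-east | 15.0 | 43.0 | 21.9 | 9.3 |

(each reading ± 1 percentage point)

- the numbers in the tables scatter with a standard deviation of 1 percentage point

* share of uncatalysed product in uncatalysed product plus target at 6.0 s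
* share of uncatalysed product in uncatalysed product plus target at 80 s
* share of uncatalysed product in uncatalysed product plus target at 15 min

Taken in slow motion, the north-west run first lays down a lead and then keeps a pace. By its first reading starting material stands at 19.8% and target lags, with more uncatalysed product than target. After that lead is laid down, the two products grow side by side, and their pace can be read. Call the late ratio, a selectivity factor, the gain in uncatalysed product over the gain in target between first and last reading. It reads 0.847 in the north-west run and 0.986 in the east run, so in these scattered readings moving partner from 1.7 equiv to 3.8 equiv changes it little. The south-east run, with half the catalyst and half the starting material, and a different partner charge besides, reads 1.66, twice the north-west value.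

Late ratio times catalyst charged therefore holds roughly steady, averaging 0.0888 M: this is the crossover catalyst level, the [free catalyst] at which both products grow equally late in a run. The flask charges 0.100 M of catalyst, so its late ratio should be 0.888, and late material should split 47.0% towards uncatalysed product. The share in the flask should start high and sink towards that late split, and this reckoning commits to a 15 min share above it, by whatever the early lead adds.

The forecast gives 93% at 6.0 s, 63% at 80 s and 53.5% at 15 min, the last standing above this late split, and holds that “target formation scales with catalyst”.

The flask gives 97.2% at 6.0 s, 65.3% at 80 s and 53.3% at 15 min.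

    starting material + free catalyst ⇌ free catalyst + open intermediate (K = 2.80, k = 0.790 L mol⁻¹ s⁻¹)
    free catalyst + open intermediate ⇌ catalyst intermediate (K = 0.750 L mol⁻¹, k = 0.130 L mol⁻¹ s⁻¹)
    partner + catalyst intermediate → free catalyst + target (k = 0.0340 L mol⁻¹ s⁻¹)
    starting material + partner → uncatalysed product (k = 0.00550 L mol⁻¹ s⁻¹)

The flask ends 6.3 points above the late split of 47.0%. Both undoing steps hold its 15 min share up, each in part: without the undoing of open intermediate into starting material the flask reads 10.6%, and without the undoing of catalyst intermediate into free catalyst and open intermediate 24.7%. The neighbour flask at 0.12 M of starting material holds 0.0240 M of catalyst, so 0.0888 M gives it a late split of 78.7%, and at 15 min it reads 80.8%.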